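**Assumption:** the configuration is taken exactly as written in the SMILES, i.e. (2E,4S,5R,7S,12S,13R), with the two carbon chains cis on the oxirane and 12-OH/13-CH2OH syn. Numbering used below: C1 = enoic acid carbon, C4/C5 = oxirane carbons, C14 = second carboxyl carbon.

## Retrosynthetic overview

- Target ⇐ hydroxide opening (acyl–O, retention) of a cis-β-lactone plus methyl ester hydrolysis; the C4–C5 oxirane ⇐ Shi epoxidation of the (2E,4Z)-dienoate.
- cis-β-Lactone ⇐ ring-expansion carbonylation of a trans-2,3-epoxy alcohol, with CO entering at the CH2OH-bearing carbon with inversion (makes C13–C14, sets C13).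
- trans-Epoxy alcohol ⇐ Sharpless epoxidation ⇐ cross-metathesis of a terminal olefin with butenediol.
- (2E,4Z)-Dienoate ⇐ one-pot Grignard → alkylcopper → propyne carbocupration → syn addition to methyl but-2-ynoate; chain ⇐ Cu-catalysed sp3–sp3 coupling of (R)-3-bromo-2-methylpropanol with a pentenyl Grignard reagent.
- Ring order: C12–C13 oxirane → expanded to the oxetan-2-one → C4–C5 oxirane → oxetanone opened in the last step.

## Route

Step 1
Reactants: 1 (R)-3-bromo-2-methylpropan-1-ol; 2 5-bromopent-1-ene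
Product: 4 (S)-2-methyloct-7-en-1-ol, via pent-4-enylmagnesium bromide 3 (not isolated)
Conditions: 2, Mg, THF, rt; then 1, Li2CuCl4 (3 mol%), THF, −78 → 0 °C (2.5 equiv of 3); NH4Cl (aq)
Reagents that add atoms: none
Why: Kochi-type copper-catalysed sp3–sp3 cross-coupling of a primary bromide with a primary Grignard reagent (one equivalent of 3 is spent on the OH); the stereocentre of 1 is not touched and only its descriptor changes from R to S through the CIP priorities.

Step 2
Reactants: 4 (S)-2-methyloct-7-en-1-ol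
Product: 5 (S)-8-bromo-7-methyloct-1-ene
Conditions: CBr4, PPh3, CH2Cl2, 0 °C → rt
Reagents that add atoms: carbon tetrabromide, BrC(Br)(Br)Br
Why: Appel reaction of a primary alcohol, an SN2 displacement at CH2 that leaves the adjacent stereocentre untouched.

Step 3
Reactants: 5 (S)-8-bromo-7-methyloct-1-ene; 6 propyne; 7 methyl but-2-ynoate
Product: 12 methyl (2E,4Z,7S)-3,5,7-trimethyltrideca-2,4,12-trienoate, via Grignard reagent 8 (not isolated), via alkylcopper 9 (not isolated), via Z-alkenylcopper 10 (not isolated), via α-cuprio dienoate 11 (not isolated)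
Conditions: Mg, THF; CuBr·SMe2 (1 equiv), Et2O/Me2S, −45 °C; 6, −25 °C, 2 h; 7, THF, −78 → −40 °C; NH4Cl (aq), −78 °C
Reagents that add atoms: none
Why: Normant carbocupration, in which syn addition of the alkylcopper to propyne (Cu on the terminal carbon) fixes 4Z, and syn conjugate addition of the alkenylcopper to the ynoate followed by protonation of the configurationally stable α-cuprio enoate with retention fixes 2E.

Step 4
Reactants: 12 methyl (2E,4Z,7S)-3,5,7-trimethyltrideca-2,4,12-trienoate; 13 (Z)-but-2-ene-1,4-diol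
Product: 14 methyl (2E,4Z,7S,12E)-14-hydroxy-3,5,7-trimethyltetradeca-2,4,12-trienoate
Conditions: 13 (3 equiv), second-generation Hoveyda–Grubbs catalyst RuCl2(=CH-C6H4-2-OiPr)(H2IMes) (3 mol%), CH2Cl2, 40 °C
Reagents that add atoms: none
Why: Olefin cross-metathesis of the terminal (type-one) olefin with excess butenediol gives the thermodynamically favoured E-allylic alcohol (minor Z isomer removed by chromatography), while the trisubstituted conjugated olefins of the dienoate do not enter the ruthenium cycle.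

Step 5
Reactants: 14 methyl (2E,4Z,7S,12E)-14-hydroxy-3,5,7-trimethyltetradeca-2,4,12-trienoate
Product: 15 methyl (2E,4Z,7S)-11-[(2S,3S)-3-(hydroxymethyl)oxiran-2-yl]-3,5,7-trimethylundeca-2,4-dienoate
Conditions: Ti(OiPr)4 (10 mol%), L-(+)-diethyl tartrate (12 mol%), t-BuOOH (2 equiv, isooctane), 4 Å MS, CH2Cl2, −20 °C
Reagents that add atoms: tert-butyl hydroperoxide, CC(C)(C)OO
Why: Sharpless asymmetric epoxidation, in which the L-(+)-tartrate titanium complex delivers oxygen to one face of the E-allylic alcohol to give the (2S,3S)-trans-epoxy alcohol (reagent control; fixes C12 as S and places the later-inverted C13), the dienoate olefins lacking the allylic OH needed for binding.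

Step 6
Reactants: 15 methyl (2E,4Z,7S)-11-[(2S,3S)-3-(hydroxymethyl)oxiran-2-yl]-3,5,7-trimethylundeca-2,4-dienoate
Product: 16 methyl (2E,4Z,7S)-11-[(2S,3R)-3-(hydroxymethyl)-4-oxooxetan-2-yl]-3,5,7-trimethylundeca-2,4-dienoate
Conditions: [(salph)Al(THF)2][Co(CO)3(PPh2OMe)] (5 mol%; salph = N,N′-bis(3,5-di-tert-butylsalicylidene)-1,2-phenylenediaminate), Ph2POMe (10 mol%), CO (40 bar), 4 Å MS, DME, 40 °C
Reagents that add atoms: carbon monoxide, [C-]#[O+]
Why: Proposed new method: the P–OMe group of the cobalt-bound phosphinite exchanges with the primary OH of 15 (MeOH goes to the sieves), so the nucleophilic cobaltate is tethered three atoms from the CH2OH-bearing oxirane carbon and, with the oxirane oxygen held by the aluminium cation, attacks that carbon intramolecularly (five-membered cobaltacycle, 5-exo, SN2 with inversion at C13) instead of the distal carbon that untethered [Co(CO)4]− prefers; CO insertion and closure of the aluminium alkoxide onto the acyl–cobalt bond then give the cis-(3R,4S)-oxetan-2-one with C12 untouched and release the cobaltate for the next phosphinite exchange; the closest known reaction type is the Lewis acid/[Co(CO)4]− ring-expansion carbonylation of epoxides to β-lactones, combined with the exchangeable phosphinite directing groups of rhodium hydroformylation and the intramolecular C2-selective hydride delivery of alkoxyaluminium hydrides to 2,3-epoxy alcohols.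

Step 7
Reactants: 16 methyl (2E,4Z,7S)-11-[(2S,3R)-3-(hydroxymethyl)-4-oxooxetan-2-yl]-3,5,7-trimethylundeca-2,4-dienoate
Product: 17 methyl (2E,4S,5R,7S)-4,5-epoxy-11-[(2S,3R)-3-(hydroxymethyl)-4-oxooxetan-2-yl]-3,5,7-trimethylundec-2-enoate
Conditions: ent-Shi ketone (L-fructose-derived 1,2:4,5-di-O-isopropylidene-β-L-erythro-2,3-hexodiulo-2,6-pyranose, 1.5 equiv), KHSO5 (as Oxone), NaHCO3 (pH 8), Na2EDTA, Bu4NHSO4 (cat.), MeCN/DMM/H2O, 0 °C
Reagents that add atoms: potassium peroxymonosulfate (Oxone), [K+].[O-]S(=O)(=O)OO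
Why: Shi asymmetric epoxidation, in which the chiral dioxirane attacks only the electron-richer γ,δ-trisubstituted olefin through the spiro transition state (the α,β-olefin is deactivated by the ester), the L-series ketone giving 4S,5R by reagent control and the stereospecific syn oxygen transfer turning the 4Z geometry into the cis arrangement of the two chains.

Step 8
Reactants: 17 methyl (2E,4S,5R,7S)-4,5-epoxy-11-[(2S,3R)-3-(hydroxymethyl)-4-oxooxetan-2-yl]-3,5,7-trimethylundec-2-enoate
Product: 18 (2E,4S,5R,7S,12S,13R)-4,5-epoxy-12-hydroxy-13-(hydroxymethyl)-3,5,7-trimethyltetradec-2-enedioic acid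
Conditions: LiOH·H2O (6 equiv), THF/MeOH/H2O (3:1:1), 0 °C → rt; then 0.5 M HCl to pH 4, 0 °C, EtOAc extraction
Reagents that add atoms: lithium hydroxide, [Li+].[OH-]
Why: Saponification, in which hydroxide opens the β-lactone at the acyl carbon (acyl–oxygen cleavage, so C12 and C13 are retained) and hydrolyses the conjugated methyl ester, while the trisubstituted oxirane is inert to cold hydroxide and survives the brief pH 4 work-up.

## Compound list

1 | (R)-3-bromo-2-methylpropan-1-ol | OC[C@@H](C)CBr | starting material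
2 | 5-bromopent-1-ene | BrCCCC=C | starting material
3 | pent-4-enylmagnesium bromide | Br[Mg]CCCC=C | intermediate
4 | (S)-2-methyloct-7-en-1-ol | OC[C@@H](C)CCCCC=C | intermediate
5 | (S)-8-bromo-7-methyloct-1-ene | BrC[C@@H](C)CCCCC=C | intermediate
6 | propyne | CC#C | starting material
7 | methyl but-2-ynoate | CC#CC(=O)OC | starting material
8 | [(2S)-2-methyloct-7-en-1-yl]magnesium bromide | Br[Mg]C[C@@H](C)CCCCC=C | intermediate
9 | [(2S)-2-methyloct-7-en-1-yl]copper (MgBr2 complex) | [Cu]C[C@@H](C)CCCCC=C | intermediate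
10 | [(1Z,4S)-2,4-dimethyldeca-1,9-dien-1-yl]copper | [Cu]/C=C(/C)\C[C@@H](C)CCCCC=C | intermediate
11 | methyl (2Z,4Z,7S)-2-cuprio-3,5,7-trimethyltrideca-2,4,12-trienoate | COC(=O)/C([Cu])=C(\C)/C=C(/C)\C[C@@H](C)CCCCC=C | intermediate
12 | methyl (2E,4Z,7S)-3,5,7-trimethyltrideca-2,4,12-trienoate | COC(=O)/C=C(\C)/C=C(/C)\C[C@@H](C)CCCCC=C | intermediate
13 | (Z)-but-2-ene-1,4-diol | OC/C=C\CO | starting material
14 | methyl (2E,4Z,7S,12E)-14-hydroxy-3,5,7-trimethyltetradeca-2,4,12-trienoate | COC(=O)/C=C(\C)/C=C(/C)\C[C@@H](C)CCCC/C=C/CO | intermediate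
15 | methyl (2E,4Z,7S)-11-[(2S,3S)-3-(hydroxymethyl)oxiran-2-yl]-3,5,7-trimethylundeca-2,4-dienoate | COC(=O)/C=C(\C)/C=C(/C)\C[C@@H](C)CCCC[C@@H]1O[C@H]1CO | intermediate
16 | methyl (2E,4Z,7S)-11-[(2S,3R)-3-(hydroxymethyl)-4-oxooxetan-2-yl]-3,5,7-trimethylundeca-2,4-dienoate | COC(=O)/C=C(\C)/C=C(/C)\C[C@@H](C)CCCC[C@@H]1OC(=O)[C@@H]1CO | intermediate
17 | methyl (2E,4S,5R,7S)-4,5-epoxy-11-[(2S,3R)-3-(hydroxymethyl)-4-oxooxetan-2-yl]-3,5,7-trimethylundec-2-enoate | COC(=O)/C=C(\C)[C@@H]1O[C@]1(C)C[C@@H](C)CCCC[C@@H]2OC(=O)[C@@H]2CO | intermediate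
18 | (2E,4S,5R,7S,12S,13R)-4,5-epoxy-12-hydroxy-13-(hydroxymethyl)-3,5,7-trimethyltetradec-2-enedioic acid (CNP0468463.2) | C/C(=C\C(=O)O)[C@@H]1O[C@]1(C)C[C@@H](C)CCCC[C@H](O)[C@@H](CO)C(=O)O | target

## Step count and risks

Total step count: 8. Longest linear sequence: 8 steps (1 → 18; fully linear).

The three steps most likely to fail:

**Step 6** (new catalyst; the regiochemistry must be forced against the inherent distal preference). The fallback uses known chemistry only, sets out from 15 and comes back at 16. H5IO6 (THF/H2O, 0 °C) cleaves the epoxy alcohol through its triol to the aldehyde methyl (2E,4Z,7S)-3,5,7-trimethyl-12-oxododeca-2,4-dienoate F1. An Evans syn-aldol reaction of F1 with the boron enolate of (R)-4-benzyl-3-[3-(4-methoxybenzyloxy)propanoyl]oxazolidin-2-one (Bu2BOTf, iPr2NEt, CH2Cl2, −78 → 0 °C) gives the syn adduct methyl (2E,4Z,7S,12S,13R)-14-[(4R)-4-benzyl-2-oxooxazolidin-3-yl]-12-hydroxy-13-[(4-methoxybenzyloxy)methyl]-3,5,7-trimethyl-14-oxotetradeca-2,4-dienoate F2. LiOH/H2O2 (THF/H2O, 0 °C) removes the auxiliary to give the β-hydroxy acid (2R,3S,8S,10Z,12E)-3-hydroxy-14-methoxy-2-[(4-methoxybenzyloxy)methyl]-8,10,12-trimethyl-14-oxotetradeca-10,12-dienoic acid F3. PhSO2Cl/pyridine (0 °C) closes it with retention to the protected cis-β-lactone methyl (2E,4Z,7S)-11-[(2S,3R)-3-[(4-methoxybenzyloxy)methyl]-4-oxooxetan-2-yl]-3,5,7-trimethylundeca-2,4-dienoate F4. DDQ (CH2Cl2/pH 7 buffer) then removes the 4-methoxybenzyl group and returns 16.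

**Step 3** (four organometallic events in one flask; the 2E geometry depends on the α-cuprio enoate 11 not isomerising before the quench, and the mono-organocopper may add sluggishly to the β-methyl ynoate). The fallback sets out from 5 and comes back at 12. The same Z-alkenylcopper 10 is made from 5 and quenched with I2 (−40 → 0 °C) to give the vinyl iodide (1Z,4S)-1-iodo-2,4-dimethyldeca-1,9-diene F5. Separately, 7 is borylated (B2pin2, CuCl/Xantphos, NaOtBu, MeOH, THF) to methyl (Z)-3-(4,4,5,5-tetramethyl-1,3,2-dioxaborolan-2-yl)but-2-enoate F6. Suzuki–Miyaura coupling of F5 with F6 (Pd(PPh3)4, K3PO4, THF/H2O, 50 °C) joins C3–C4 with retention of both olefin geometries and gives 12.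

**Step 7** (the base-labile β-lactone sits in the buffered oxidation, which forces the low-pH, high-ketone-loading protocol; the cis-trisubstituted dienoate is also a less precedented olefin class). Partial lactone hydrolysis here is not fatal, because step 8 converges both forms. The fallback changes the end game, sets out from 16 and comes back at 18. 16 is saponified first (LiOH, THF/MeOH/H2O, rt) to (2E,4Z,7S,12S,13R)-12-hydroxy-13-(hydroxymethyl)-3,5,7-trimethyltetradeca-2,4-dienedioic acid F7. The epoxidation then becomes the last step, run on the dicarboxylate under the catalytic high-pH protocol (ent-Shi ketone 30 mol%, KHSO5, K2CO3, pH 10.5, MeCN/DMM/H2O, 0 °C), followed by acidification to pH 4, which gives 18 directly. No lactone is present during the oxidation and the oxirane never meets LiOH. This does not address poor facial selectivity, which would need a different oxidation method.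

## Further compounds

F1 | step 6 | methyl (2E,4Z,7S)-3,5,7-trimethyl-12-oxododeca-2,4-dienoate | COC(=O)/C=C(\C)/C=C(/C)\C[C@@H](C)CCCCC=O
F2 | step 6 | methyl (2E,4Z,7S,12S,13R)-14-[(4R)-4-benzyl-2-oxooxazolidin-3-yl]-12-hydroxy-13-[(4-methoxybenzyloxy)methyl]-3,5,7-trimethyl-14-oxotetradeca-2,4-dienoate | COC(=O)/C=C(\C)/C=C(/C)\C[C@@H](C)CCCC[C@H](O)[C@@H](COCc1ccc(OC)cc1)C(=O)N1[C@H](Cc2ccccc2)COC1=O
F3 | step 6 | (2R,3S,8S,10Z,12E)-3-hydroxy-14-methoxy-2-[(4-methoxybenzyloxy)methyl]-8,10,12-trimethyl-14-oxotetradeca-10,12-dienoic acid | COC(=O)/C=C(\C)/C=C(/C)\C[C@@H](C)CCCC[C@H](O)[C@@H](COCc1ccc(OC)cc1)C(=O)O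
F4 | step 6 | methyl (2E,4Z,7S)-11-[(2S,3R)-3-[(4-methoxybenzyloxy)methyl]-4-oxooxetan-2-yl]-3,5,7-trimethylundeca-2,4-dienoate | COC(=O)/C=C(\C)/C=C(/C)\C[C@@H](C)CCCC[C@@H]1OC(=O)[C@@H]1COCc1ccc(OC)cc1
F5 | step 3 | (1Z,4S)-1-iodo-2,4-dimethyldeca-1,9-diene | I/C=C(/C)\C[C@@H](C)CCCCC=C
F6 | step 3 | methyl (Z)-3-(4,4,5,5-tetramethyl-1,3,2-dioxaborolan-2-yl)but-2-enoate | COC(=O)/C=C(\C)/B1OC(C)(C)C(C)(C)O1
F7 | step 7 | (2E,4Z,7S,12S,13R)-12-hydroxy-13-(hydroxymethyl)-3,5,7-trimethyltetradeca-2,4-dienedioic acid | OC(=O)/C=C(\C)/C=C(/C)\C[C@@H](C)CCCC[C@H](O)[C@@H](CO)C(=O)O
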